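**Retrosynthetic overview**

1. The last bonds cut are the two O–Si bonds and the C8–C(sp2) bond, which comes from a Suzuki–Miyaura coupling of an (S)-8-bromoflavanone with an (R,Z)-alkenylboronate.
2. Ring C is opened at C4–C4a, giving an (S)-3-aryloxy-3-phenylpropanoic acid that closes by intramolecular Friedel–Crafts acylation. The strategy rests on C4a of ring A being para to the C7 oxygen and ortho to O1, while C8, the only other position ortho to O1, is occupied (Br, later the side chain).
3. The C2–O1 bond comes from a Mitsunobu inversion of ethyl (R)-3-hydroxy-3-phenylpropanoate with mono-silylated 2-bromoresorcinol; this sets C2 as S.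
4. The side chain comes from (R)-2-methylglycidol: alkyne homologation, acetate opening of the epoxide, and trans-hydroboration to the (Z)-alkenylboronate.
5. Ring order: rings A and B are bought; ring C is the only ring formed (step 4).

Key step: step 4

Remark: the C7 oxygen is carried through the ring closure as its triisopropylsilyl ether, because trifluoroacetic anhydride would acylate a free C7 hydroxyl and deactivate C4a; the same ether then serves in the cross-coupling. (R)-2-Methylglycidol is taken as purchasable (otherwise one Sharpless epoxidation from 2-methylprop-2-en-1-ol).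

**Route**

Step 1
Reactants: 1 2-bromoresorcinol
Product: 2 2-bromo-3-[(triisopropylsilyl)oxy]phenol
Conditions: TIPSCl (0.9 equiv), imidazole, DMF, 0 °C → rt
Reagents that add atoms: triisopropylsilyl chloride, CC(C)[Si](Cl)(C(C)C)C(C)C
Why: Silyl ether formation on a symmetric diol with a sub-stoichiometric amount of a bulky chloride should give mainly the mono-ether, since the two hydroxyls are equivalent and diol and bis-ether are removed by chromatography.

Step 2
Reactants: 2 2-bromo-3-[(triisopropylsilyl)oxy]phenol; 3 ethyl (R)-3-hydroxy-3-phenylpropanoate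
Product: 4 ethyl (S)-3-{2-bromo-3-[(triisopropylsilyl)oxy]phenoxy}-3-phenylpropanoate
Conditions: PPh3, DIAD, toluene, 0 °C → rt
Reagents that add atoms: none
Why: In this Mitsunobu etherification the acidic ortho-bromophenol displaces the oxyphosphonium of the secondary benzylic alcohol by SN2 with inversion, so the R carbinol becomes the S ether carbon (the future C2), and low temperature in toluene limits elimination to ethyl cinnamate.

Step 3
Reactants: 4 ethyl (S)-3-{2-bromo-3-[(triisopropylsilyl)oxy]phenoxy}-3-phenylpropanoate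
Product: 6 (S)-3-{2-bromo-3-[(triisopropylsilyl)oxy]phenoxy}-3-phenylpropanoic acid, via trimethylstannyl ester 5 (not isolated)
Conditions: Me3SnOH, 1,2-dichloroethane, 80 °C; then dilute aq. HCl wash
Reagents that add atoms: trimethyltin hydroxide, C[Sn](C)(C)O
Why: Ester cleavage with Me3SnOH runs under nearly neutral conditions through the stannyl ester, which should avoid both E1cB loss of the β-aryloxide and attack on the aryl silyl ether that aqueous LiOH would risk.

Step 4
Reactants: 6 (S)-3-{2-bromo-3-[(triisopropylsilyl)oxy]phenoxy}-3-phenylpropanoic acid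
Product: 8 (S)-8-bromo-2-phenyl-7-[(triisopropylsilyl)oxy]chroman-4-one, via mixed trifluoroacetic anhydride 7 (not isolated)
Conditions: TFAA (3 equiv), TfOH (5 mol %), CH2Cl2, −20 → 0 °C
Reagents that add atoms: none
Why: TFAA converts acid 6 into mixed anhydride 7, which TfOH ionises to an acylium equivalent that is attacked by C4a of ring A, and loss of the proton from the arenium ion restores aromaticity and gives the aryl ketone. The closest known reaction type is the intramolecular Friedel–Crafts acylation of 3-aryloxypropanoic acids to chroman-4-ones. Ring C closes as a six-membered ring, the new C4–C4a bond forming exo to the acyl C=O while the O1–C2–C3 tether holds the electrophile over the ortho carbon. No stereocentre is created, and C2, set in step 2, has none of its bonds involved and should keep the S configuration. The step needs regioselectivity and survival of the benzylic C2–O1 ether: C8, the other position ortho to O1, carries bromine, and C4a is para to the C7 silyloxy donor and ortho to O1, so acylation should proceed at or below 0 °C, where ionisation of the C2–O1 bond (further disfavoured by the β-acyl group) and loss of the aryl silyl ether should not compete.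

Step 5
Reactants: 9 (R)-2-methylglycidol
Product: 10 (S)-2-methyloxirane-2-carbaldehyde
Conditions: TEMPO (10 mol %), PhI(OAc)2, CH2Cl2, rt; crude solution used at once
Reagents that add atoms: none
Why: The oxoammonium-mediated oxidation of a primary alcohol stops at the aldehyde and leaves the epoxide intact, and the quaternary α-carbon cannot epimerise (the descriptor changes to S only through the CIP priorities).

Step 6
Reactants: 10 (S)-2-methyloxirane-2-carbaldehyde
Product: 11 (R)-2-ethynyl-2-methyloxirane
Conditions: dimethyl (1-diazo-2-oxopropyl)phosphonate, K2CO3, MeOH, 0 °C → rt; kept as an ether solution (volatile)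
Reagents that add atoms: dimethyl (1-diazo-2-oxopropyl)phosphonate, COP(=O)(OC)C(=[N+]=[N-])C(C)=O
Why: In the Ohira–Bestmann (Seyferth–Gilbert) homologation the diazomethylphosphonate anion formed by methanolysis adds to the aldehyde, and loss of phosphate and N2 followed by a 1,2-hydrogen shift gives the terminal alkyne without touching any bond of the quaternary stereocentre.

Step 7
Reactants: 11 (R)-2-ethynyl-2-methyloxirane
Product: 12 (R)-2-hydroxy-2-methylbut-3-yn-1-yl acetate
Conditions: AcOH (3 equiv), CsOAc (0.3 equiv), DMF, 60 °C, sealed vessel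
Reagents that add atoms: acetic acid, CC(=O)O
Why: Acetate opens the 2,2-disubstituted epoxide by SN2 attack at the unhindered CH2 terminus under AcOH buffering, so the primary acetate and tertiary alcohol arise in one operation and the C–O bond at the stereocentre is retained.

Step 8
Reactants: 12 (R)-2-hydroxy-2-methylbut-3-yn-1-yl acetate
Product: 13 (R)-2-methyl-2-[(trimethylsilyl)oxy]but-3-yn-1-yl acetate
Conditions: TMSCl, imidazole, DMF, rt
Reagents that add atoms: trimethylsilyl chloride, C[Si](C)(C)Cl
Why: Silylation of the tertiary propargylic alcohol masks the O–H that would otherwise consume pinacolborane in the next step, and the acetate is inert to these conditions.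

Step 9
Reactants: 13 (R)-2-methyl-2-[(trimethylsilyl)oxy]but-3-yn-1-yl acetate
Product: 14 (R,Z)-2-methyl-4-(4,4,5,5-tetramethyl-1,3,2-dioxaborolan-2-yl)-2-[(trimethylsilyl)oxy]but-3-en-1-yl acetate
Conditions: HBpin (0.85 equiv), [Rh(cod)Cl]2 (1.5 mol %), P(i-Pr)3 (6 mol %), Et3N, cyclohexane, rt
Reagents that add atoms: pinacolborane, [H]B1OC(C)(C)C(C)(C)O1
Why: The rhodium-catalysed trans-hydroboration of terminal alkynes proceeds through a rhodium vinylidene and places boron on the terminal carbon cis to the carbinol carbon, which should give the (Z)-alkenylboronate with the remote stereocentre untouched.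

Step 10
Reactants: 8 (S)-8-bromo-2-phenyl-7-[(triisopropylsilyl)oxy]chroman-4-one; 14 (R,Z)-2-methyl-4-(4,4,5,5-tetramethyl-1,3,2-dioxaborolan-2-yl)-2-[(trimethylsilyl)oxy]but-3-en-1-yl acetate
Product: 15 (R,Z)-2-methyl-4-{(S)-4-oxo-2-phenyl-7-[(triisopropylsilyl)oxy]chroman-8-yl}-2-[(trimethylsilyl)oxy]but-3-en-1-yl acetate
Conditions: Pd(OAc)2 (5 mol %), SPhos (10 mol %), K3PO4, THF/H2O (10:1), 40 °C
Reagents that add atoms: none
Why: In this Suzuki–Miyaura coupling SPhos-ligated zerovalent palladium should insert into the hindered, electron-rich C8–Br bond, and transmetalation and reductive elimination retain the Z geometry, while the mild phosphate base at 40 °C should spare the acetate and keep ring C from opening by retro-oxa-Michael reaction.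

Step 11
Reactants: 15 (R,Z)-2-methyl-4-{(S)-4-oxo-2-phenyl-7-[(triisopropylsilyl)oxy]chroman-8-yl}-2-[(trimethylsilyl)oxy]but-3-en-1-yl acetate
Product: 16 (R,Z)-2-hydroxy-4-[(S)-7-hydroxy-4-oxo-2-phenylchroman-8-yl]-2-methylbut-3-en-1-yl acetate (CNP0372308.1)
Conditions: TBAF (3 equiv), AcOH (3 equiv), THF, 0 °C; pH 7 buffer work-up
Reagents that add atoms: none
Why: Fluoride cleaves both Si–O bonds, and the AcOH buffer keeps the medium near neutral so that the phenoxide should not open ring C, the acetate should not migrate or hydrolyse, and the tertiary allylic alcohol should not ionise toward a 2H-chromene.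

**Compound list**

1 | 2-bromoresorcinol (2-bromobenzene-1,3-diol) | Oc1cccc(O)c1Br | starting material
2 | 2-bromo-3-[(triisopropylsilyl)oxy]phenol | Oc1cccc(O[Si](C(C)C)(C(C)C)C(C)C)c1Br | intermediate
3 | ethyl (R)-3-hydroxy-3-phenylpropanoate | O[C@@H](c1ccccc1)CC(=O)OCC | starting material
4 | ethyl (S)-3-{2-bromo-3-[(triisopropylsilyl)oxy]phenoxy}-3-phenylpropanoate | CC(C)[Si](C(C)C)(C(C)C)Oc1cccc(O[C@H](c2ccccc2)CC(=O)OCC)c1Br | intermediate
5 | trimethylstannyl (S)-3-{2-bromo-3-[(triisopropylsilyl)oxy]phenoxy}-3-phenylpropanoate | CC(C)[Si](C(C)C)(C(C)C)Oc1cccc(O[C@H](c2ccccc2)CC(=O)O[Sn](C)(C)C)c1Br | intermediate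
6 | (S)-3-{2-bromo-3-[(triisopropylsilyl)oxy]phenoxy}-3-phenylpropanoic acid | CC(C)[Si](C(C)C)(C(C)C)Oc1cccc(O[C@H](c2ccccc2)CC(=O)O)c1Br | intermediate
7 | (S)-3-{2-bromo-3-[(triisopropylsilyl)oxy]phenoxy}-3-phenylpropanoic trifluoroacetic anhydride | CC(C)[Si](C(C)C)(C(C)C)Oc1cccc(O[C@H](c2ccccc2)CC(=O)OC(=O)C(F)(F)F)c1Br | intermediate
8 | (S)-8-bromo-2-phenyl-7-[(triisopropylsilyl)oxy]chroman-4-one | CC(C)[Si](C(C)C)(C(C)C)Oc1ccc2c(c1Br)O[C@H](c1ccccc1)CC2=O | intermediate
9 | (R)-2-methylglycidol, [(2R)-2-methyloxiran-2-yl]methanol | OC[C@]1(C)CO1 | starting material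
10 | (S)-2-methyloxirane-2-carbaldehyde | O=C[C@]1(C)CO1 | intermediate
11 | (R)-2-ethynyl-2-methyloxirane | C#C[C@]1(C)CO1 | intermediate
12 | (R)-2-hydroxy-2-methylbut-3-yn-1-yl acetate | CC(=O)OC[C@](C)(O)C#C | intermediate
13 | (R)-2-methyl-2-[(trimethylsilyl)oxy]but-3-yn-1-yl acetate | CC(=O)OC[C@](C)(O[Si](C)(C)C)C#C | intermediate
14 | (R,Z)-2-methyl-4-(4,4,5,5-tetramethyl-1,3,2-dioxaborolan-2-yl)-2-[(trimethylsilyl)oxy]but-3-en-1-yl acetate | CC(=O)OC[C@](C)(O[Si](C)(C)C)/C=C\B1OC(C)(C)C(C)(C)O1 | intermediate
15 | (R,Z)-2-methyl-4-{(S)-4-oxo-2-phenyl-7-[(triisopropylsilyl)oxy]chroman-8-yl}-2-[(trimethylsilyl)oxy]but-3-en-1-yl acetate | CC(=O)OC[C@](C)(O[Si](C)(C)C)/C=C\c1c(O[Si](C(C)C)(C(C)C)C(C)C)ccc2c1O[C@H](c1ccccc1)CC2=O | intermediate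
16 | (R,Z)-2-hydroxy-4-[(S)-7-hydroxy-4-oxo-2-phenylchroman-8-yl]-2-methylbut-3-en-1-yl acetate | CC(=O)OC[C@](C)(O)/C=C\c1c(O)ccc2c1O[C@H](c1ccccc1)CC2=O | target

**Step count**

Total: 11 steps. Longest linear sequence: 7 steps (steps 5–11, from (R)-2-methylglycidol); the aryl branch (steps 1–4) joins at step 10.

**Steps most likely to fail**

Step 4. The acid medium may ionise the benzylic C2–O1 ether (erosion of configuration at C2, or fragmentation to a cinnamic acid and the phenol). Alternatively the meta bromine may slow acylation so far that the mixed anhydride is only hydrolysed on work-up. In the fallback, C2 would be set after ring C exists, setting out from 1 and coming back at 8. 2-Bromoresorcinol 1 would be C-acetylated (AcOH, BF3·OEt2, 90 °C) to 1-(3-bromo-2,4-dihydroxyphenyl)ethanone F1. Its non-chelated 4-hydroxyl would be silylated (TIPSCl, imidazole) to 1-{3-bromo-2-hydroxy-4-[(triisopropylsilyl)oxy]phenyl}ethanone F2. Condensation with N,N-dimethylformamide dimethyl acetal would give the enaminone (E)-1-{3-bromo-2-hydroxy-4-[(triisopropylsilyl)oxy]phenyl}-3-(dimethylamino)prop-2-en-1-one F3, which aqueous HCl in CH2Cl2 would close to 8-bromo-7-[(triisopropylsilyl)oxy]-4H-chromen-4-one F4. Enantioselective conjugate addition of phenylboronic acid would then return to 8. The catalyst would be Pd(OCOCF3)2 with the t-BuPyOx enantiomer that delivers phenyl to the face giving 2S (NH4PF6, H2O, 1,2-dichloroethane, 60 °C); palladium stays divalent throughout, so the C8–Br bond should not be inserted.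

Step 10. Oxidative addition into the doubly ortho-substituted, electron-rich bromide may be slow. The boronate may undergo Z-to-E isomerisation or protodeboronation. The base may open ring C and scramble C2. In the fallback the C8–C bond would be made through the alkyne and the geometry set by syn hydrogenation, setting out from 8 and 13 and coming back at 15. Room-temperature Sonogashira coupling of 8 with 13 (Pd(PhCN)2Cl2, P(t-Bu)3, CuI, HN(i-Pr)2, dioxane) would give (R)-2-methyl-4-{(S)-4-oxo-2-phenyl-7-[(triisopropylsilyl)oxy]chroman-8-yl}-2-[(trimethylsilyl)oxy]but-3-yn-1-yl acetate F5. Semi-hydrogenation of F5 (H2, Pd on CaCO3 poisoned with Pb(OAc)2, quinoline, EtOAc) would then give 15.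

Step 9. The quaternary propargylic carbon may retard vinylidene formation, and rhodium hydride species may isomerise the Z product to E or over-reduce it. In the fallback the geometry would come from a syn diimide reduction, setting out from 13 and coming back at 14. Iodination of 13 (N-iodosuccinimide, AgNO3 cat., acetone) would give (R)-4-iodo-2-methyl-2-[(trimethylsilyl)oxy]but-3-yn-1-yl acetate F6. Diimide generated from 2-nitrobenzenesulfonylhydrazide and Et3N would reduce it to (R,Z)-4-iodo-2-methyl-2-[(trimethylsilyl)oxy]but-3-en-1-yl acetate F7. Stereoretentive borylation of F7 (B2pin2, PdCl2(dppf), KOPh, toluene, 50 °C) would return to 14.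

**Further compounds**

F1 | step 4 | 1-(3-bromo-2,4-dihydroxyphenyl)ethanone | CC(=O)c1ccc(O)c(Br)c1O
F2 | step 4 | 1-{3-bromo-2-hydroxy-4-[(triisopropylsilyl)oxy]phenyl}ethanone | CC(=O)c1ccc(O[Si](C(C)C)(C(C)C)C(C)C)c(Br)c1O
F3 | step 4 | (E)-1-{3-bromo-2-hydroxy-4-[(triisopropylsilyl)oxy]phenyl}-3-(dimethylamino)prop-2-en-1-one | CN(C)/C=C/C(=O)c1ccc(O[Si](C(C)C)(C(C)C)C(C)C)c(Br)c1O
F4 | step 4 | 8-bromo-7-[(triisopropylsilyl)oxy]-4H-chromen-4-one | CC(C)[Si](C(C)C)(C(C)C)Oc1ccc2c(c1Br)occc2=O
F5 | step 10 | (R)-2-methyl-4-{(S)-4-oxo-2-phenyl-7-[(triisopropylsilyl)oxy]chroman-8-yl}-2-[(trimethylsilyl)oxy]but-3-yn-1-yl acetate | CC(=O)OC[C@](C)(O[Si](C)(C)C)C#Cc1c(O[Si](C(C)C)(C(C)C)C(C)C)ccc2c1O[C@H](c1ccccc1)CC2=O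
F6 | step 9 | (R)-4-iodo-2-methyl-2-[(trimethylsilyl)oxy]but-3-yn-1-yl acetate | CC(=O)OC[C@](C)(O[Si](C)(C)C)C#CI
F7 | step 9 | (R,Z)-4-iodo-2-methyl-2-[(trimethylsilyl)oxy]but-3-en-1-yl acetate | CC(=O)OC[C@](C)(O[Si](C)(C)C)/C=C\I
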